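**Retrosynthetic overview**
1. Target 38 ⇐ C3 ketone 37 (catalyst-controlled CBS reduction) ⇐ 8-hydroxy keto lactone 35 + angelic acid 36 (Yamaguchi esterification).
2. Lactone ring (formed second) ⇐ oxidative lactonisation of the 6-OH/12-OH 2-methylene-1,4-diol of macrocycle 32; ten-membered carbocycle (formed first) ⇐ Nozaki–Hiyama–Kishi closure of C2–C3 in vinyl iodide/Z-enal 30.
3. 30 ⇐ Still–Gennari olefination (Z-C4=C5), Takai olefination (E-C1=C2–I), Sharpless epoxidation/LiAlH4 (C10), Hosomi–Sakurai allylation of aldehyde 9 (C8–C9, Felkin/1,3-anti).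
4. 9 ⇐ Fráter–Seebach allylation (C7) of hydroxy ester 4 ⇐ ketoreductase reduction of β-keto ester 3 (C6); the allyl group becomes C11–C12 and C13 comes from Eschenmoser's salt.

Assumption: 1, 2, 5, 10, 27 and 36 are bought (all achiral); locants C1–C15 in the short names are those of the germacranolide target (C12 lactone carbonyl, C13 exocyclic CH2), and the SMILES in the compound list are definitive.

**Step 1**
Reactants: 1 ethyl 4-chloro-3-oxobutanoate; 2 4-methoxybenzyl alcohol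
Product: 3 ethyl 4-[(4-methoxybenzyl)oxy]-3-oxobutanoate
Conditions: NaH (2.2 equiv), THF, 0 °C → rt; aq. HCl work-up
Reagents that add atoms: none
Why: Williamson etherification; the alkoxide of 2 displaces the activated chloride while the keto ester is held as its enolate.

**Step 2**
Reactants: 3 PMB keto ester
Product: 4 ethyl (3R)-3-hydroxy-4-[(4-methoxybenzyl)oxy]butanoate
Conditions: (R)-selective ketoreductase, NADP+ (cat.), iPrOH (10 vol %), phosphate buffer pH 7, 30 °C
Reagents that add atoms: none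
Why: Enzymatic asymmetric reduction of a β-keto ester by a ketoreductase; NADPH hydride (recycled by isopropanol) is delivered to one carbonyl face in the active site and sets C6, the first stereocentre.

**Step 3**
Reactants: 4 (3R)-hydroxy ester; 5 allyl bromide
Product: 7 ethyl (2S,3R)-2-allyl-3-hydroxy-4-[(4-methoxybenzyl)oxy]butanoate, via dilithium alkoxide-enolate 6 (not isolated)
Conditions: LiN(iPr)2 (2.2 equiv, commercial solution), THF, −78 → −20 °C; then 5, DMPU, −78 → −20 °C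
Reagents that add atoms: none
Why: Fráter–Seebach alkylation; the chelated lithium alkoxide-enolate is allylated anti to the β-oxygen, which sets C7.

**Step 4**
Reactants: 7 anti allyl hydroxy ester
Product: 8 O6-triethylsilyl ether of 7
Conditions: Et3SiCl, imidazole, CH2Cl2, 0 °C → rt
Reagents that add atoms: chlorotriethylsilane CC[Si](Cl)(CC)CC
Why: Silylation of the secondary alcohol gives the β-silyloxy group needed for 1,3-induction in step 6 and keeps O6 masked until after ring closure.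

**Step 5**
Reactants: 8 O6-TES ester
Product: 9 (2S,3R)-2-allyl-4-[(4-methoxybenzyl)oxy]-3-(triethylsilyloxy)butanal
Conditions: iBu2AlH (1.1 equiv), CH2Cl2, −78 °C; Rochelle-salt work-up
Reagents that add atoms: none
Why: Partial ester reduction; the chelated tetrahedral aluminium hemiacetal survives at −78 °C and releases the C8 aldehyde on work-up.

**Step 6**
Reactants: 9 C8 aldehyde; 10 2-[(trimethylsilyl)methyl]prop-2-en-1-yl acetate
Product: 11 C8 homoallylic alcohol (6R,7R,8S)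
Conditions: BF3·OEt2, CH2Cl2, −78 °C; aq. NaHCO3
Reagents that add atoms: none
Why: Hosomi–Sakurai allylation through an open transition state; Felkin control by C7 and 1,3-anti induction by the β-silyloxy group reinforce each other in this anti-configured aldehyde (Evans merged model) and set C8.

**Step 7**
Reactants: 11 C8 homoallylic alcohol
Product: 12 O8-triisopropylsilyl ether of 11
Conditions: iPr3SiOTf, 2,6-lutidine, CH2Cl2, 0 °C
Reagents that add atoms: triisopropylsilyl trifluoromethanesulfonate CC(C)[Si](OS(=O)(=O)C(F)(F)F)(C(C)C)C(C)C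
Why: Silyl ether formation; the robust TIPS group keeps O8 blocked until the lactone is closed on O6.

**Step 8**
Reactants: 12 O8-TIPS allylic acetate
Product: 13 2-substituted allylic alcohol
Conditions: K2CO3 (cat.), MeOH, 0 °C
Reagents that add atoms: none
Why: Zemplén-type transesterification removes the acetate without touching the silyl or PMB ethers.

**Step 9**
Reactants: 13 allylic alcohol
Product: 14 (10S)-2,2-disubstituted epoxy alcohol
Conditions: Ti(OiPr)4 (10 mol %), L-(+)-diethyl tartrate (12 mol %), tBuOOH, 4 Å molecular sieves, CH2Cl2, −20 °C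
Reagents that add atoms: tert-butyl hydroperoxide CC(C)(C)OO
Why: Sharpless asymmetric epoxidation; the titanium tartrate catalyst delivers oxygen to one face of the 1,1-disubstituted olefin under reagent control and fixes the C10–O bond.

**Step 10**
Reactants: 14 epoxy alcohol
Product: 15 C10/C1 diol (tertiary carbinol with C14 methyl)
Conditions: LiAlH4, THF, 0 °C
Reagents that add atoms: none
Why: Hydride opens the epoxide by SN2 attack at the unsubstituted CH2, which becomes the C14 methyl; C10 is untouched.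

**Step 11**
Reactants: 15 diol
Product: 16 bis-triethylsilyl ether (O1 and O10)
Conditions: Et3SiOTf (2.5 equiv), 2,6-lutidine, CH2Cl2, −78 → 0 °C
Reagents that add atoms: triethylsilyl trifluoromethanesulfonate CC[Si](CC)(CC)OS(=O)(=O)C(F)(F)F
Why: The silyl triflate silylates both the primary and the hindered tertiary hydroxyl, protecting the 1,2-diol from periodate.

**Step 12**
Reactants: 16 bis-TES ether
Product: 18 C12 aldehyde, via vicinal diol 17 (not isolated)
Conditions: OsO4 (2 mol %), NaIO4, 2,6-lutidine, 1,4-dioxane/H2O 3:1, rt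
Reagents that add atoms: osmium tetroxide O=[Os](=O)(=O)=O (catalytic oxygen carrier); sodium periodate [Na+].[O-]I(=O)(=O)=O
Why: Lemieux–Johnson oxidation; the allyl group is the only olefin present, so dihydroxylation and glycol cleavage give the C11–C12 aldehyde.

**Step 13**
Reactants: 18 C12 aldehyde
Product: 20 α-methylene aldehyde (C13 installed), via Mannich base 19 (not isolated)
Conditions: CH2=NMe2+ I−, Et3N, CH2Cl2, rt
Reagents that add atoms: N,N-dimethylmethyleneiminium iodide C=[N+](C)C.[I-]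
Why: Mannich reaction at the aldehyde α-carbon C11 followed by β-elimination of dimethylamine (Eschenmoser methylenation); C7 is not enolisable at this point.

**Step 14**
Reactants: 20 α-methylene aldehyde
Product: 21 C12 allylic alcohol
Conditions: iBu2AlH, CH2Cl2, −78 °C
Reagents that add atoms: none
Why: Clean 1,2-reduction of the enal.

**Step 15**
Reactants: 21 allylic alcohol
Product: 22 O12-tert-butyldimethylsilyl ether
Conditions: tBuMe2SiCl, imidazole, CH2Cl2, rt
Reagents that add atoms: tert-butyldimethylsilyl chloride CC(C)(C)[Si](C)(C)Cl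
Why: Silylation of the unhindered primary alcohol with a group that survives the Swern conditions of step 16.

**Step 16**
Reactants: 22 O12-TBS ether
Product: 23 C1 aldehyde (α-silyloxy, quaternary C10)
Conditions: (COCl)2, DMSO, CH2Cl2, −78 → −30 °C; then Et3N, −78 °C → rt
Reagents that add atoms: none
Why: Swern oxidation applied directly to the primary triethylsilyl ether; secondary and tertiary TES, TBS and TIPS ethers are inert.

**Step 17**
Reactants: 23 C1 aldehyde
Product: 24 (E)-vinyl iodide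
Conditions: CrCl2 (8 equiv), CHI3 (3 equiv), THF/1,4-dioxane 1:4, 0 °C → rt
Reagents that add atoms: iodoform IC(I)I
Why: Takai olefination; the geminal dichromium reagent gives the E-iodoalkene, strongly favoured for a hindered aldehyde.

**Step 18**
Reactants: 24 vinyl iodide
Product: 25 C5 primary alcohol
Conditions: 2,3-dichloro-5,6-dicyano-1,4-benzoquinone (DDQ), CH2Cl2/pH 7 buffer, 0 °C
Reagents that add atoms: none
Why: Oxidative cleavage of the PMB ether under neutral conditions; silyl ethers, the vinyl iodide and the 1,1-disubstituted olefin are untouched.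

**Step 19**
Reactants: 25 C5 alcohol
Product: 26 C5 aldehyde (α-silyloxy)
Conditions: Dess–Martin periodinane, NaHCO3, CH2Cl2, 0 °C → rt
Reagents that add atoms: none
Why: Mild buffered oxidation that does not epimerise the α-silyloxy aldehyde.

**Step 20**
Reactants: 26 C5 aldehyde; 27 ethyl 2-[bis(2,2,2-trifluoroethoxy)phosphoryl]propanoate
Product: 28 (Z)-α-methyl enoate
Conditions: KN(SiMe3)2, 18-crown-6, THF, −78 °C
Reagents that add atoms: none
Why: Still–Gennari olefination; fast collapse of the kinetic adduct of the trifluoroethyl phosphonate gives the Z-trisubstituted C4=C5 olefin (C3 cis to C6).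

**Step 21**
Reactants: 28 Z-enoate
Product: 29 Z-allylic alcohol (C3)
Conditions: iBu2AlH (2.5 equiv), CH2Cl2, −78 °C
Reagents that add atoms: none
Why: Ester reduction; O6 is still silylated, so the Z-γ-oxygenated system cannot close to a butenolide.

**Step 22**
Reactants: 29 Z-allylic alcohol
Product: 30 Z-enal
Conditions: Dess–Martin periodinane, NaHCO3, CH2Cl2, 0 °C; used at once
Reagents that add atoms: none
Why: Buffered oxidation keeps the Z geometry of the α-methyl enal.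

**Step 23**
Reactants: 30 Z-enal vinyl iodide
Product: 31 ten-membered carbocyclic C3 carbinol (both C3 epimers)
Conditions: CrCl2 (15 equiv), NiCl2 (0.2 equiv), DMSO, rt, 0.003 M, syringe-pump addition
Reagents that add atoms: none
Why: Intramolecular Nozaki–Hiyama–Kishi reaction; the alkenylchromium species formed with retention of the E geometry adds chemoselectively to the aldehyde and closes C2–C3. The C3 configuration is left open because it is erased in step 25.

**Step 24**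
Reactants: 31 macrocyclic carbinol
Product: 32 macrocyclic tetraol (O8-TIPS retained)
Conditions: HF·pyridine, pyridine, THF, 0 °C → rt
Reagents that add atoms: none
Why: Buffered fluoride removes the two TES ethers and the primary allylic TBS ether much faster than the hindered secondary TIPS ether.

**Step 25**
Reactants: 32 tetraol
Product: 34 3-oxo α-methylene lactone (O8-TIPS), via hydroxy lactone 33 (not isolated)
Conditions: TEMPO (20 mol %), PhI(OAc)2, CH2Cl2, rt; then Dess–Martin periodinane, NaHCO3, 0 °C → rt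
Reagents that add atoms: none
Why: Oxidative lactonisation; the primary allylic C12 alcohol is oxidised, the enal is trapped by 6-OH as a lactol and oxidised to the cis-fused α-methylene-γ-lactone, and only then is the bis-allylic C3 carbinol oxidised to the dienone.

**Step 26**
Reactants: 34 keto lactone TIPS ether
Product: 35 8,10-dihydroxy keto lactone
Conditions: HF·pyridine (excess), THF, rt
Reagents that add atoms: none
Why: Fluoride cleavage of the remaining silyl ether; the lactone and the dienone tolerate the weakly acidic medium.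

**Step 27**
Reactants: 35 diol; 36 angelic acid
Product: 37 8-O-angeloyl 3-oxo lactone
Conditions: 36, 2,4,6-trichlorobenzoyl chloride, Et3N, toluene, rt; then 35, 80 °C (no DMAP)
Reagents that add atoms: none
Why: Yamaguchi esterification; the secondary 8-OH is acylated while the tertiary 10-OH is inert, and omitting a nucleophilic catalyst avoids angelate-to-tiglate isomerisation.

**Step 28**
Reactants: 37 3-oxo angelate
Product: 38 target (3S,6S,7R,8S,10S)
Conditions: (R)-2-methyl-CBS-oxazaborolidine (1 equiv), catecholborane (3 equiv), toluene/CH2Cl2, −78 °C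
Reagents that add atoms: none
Why: Corey–Bakshi–Shibata reduction; the α-methyl-substituted alkenyl arm (C4) is taken as the large group and the C2 arm as the small one, so the (R)-catalyst should deliver hydride to give 3S. Catecholborane at −78 °C leaves the lactone, the angelate and the olefins alone.

**Compound list**
1 | ethyl 4-chloro-3-oxobutanoate | CCOC(=O)CC(=O)CCl | starting material
2 | (4-methoxyphenyl)methanol | COc1ccc(CO)cc1 | starting material
3 | ethyl 4-[(4-methoxybenzyl)oxy]-3-oxobutanoate | CCOC(=O)CC(=O)COCc1ccc(OC)cc1 | intermediate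
4 | ethyl (3R)-3-hydroxy-4-[(4-methoxybenzyl)oxy]butanoate | COc1ccc(COC[C@H](O)CC(=O)OCC)cc1 | intermediate
5 | 3-bromoprop-1-ene (allyl bromide) | C=CCBr | starting material
6 | dilithium alkoxide-enolate of 4 | COc1ccc(COC[C@H](O[Li])C=C(O[Li])OCC)cc1 | intermediate
7 | ethyl (2S,3R)-2-allyl-3-hydroxy-4-[(4-methoxybenzyl)oxy]butanoate | COc1ccc(COC[C@H](O)[C@H](CC=C)C(=O)OCC)cc1 | intermediate
8 | ethyl (2S,3R)-2-allyl-4-[(4-methoxybenzyl)oxy]-3-(triethylsilyloxy)butanoate | COc1ccc(COC[C@H](O[Si](CC)(CC)CC)[C@H](CC=C)C(=O)OCC)cc1 | intermediate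
9 | (2S,3R)-2-allyl-4-[(4-methoxybenzyl)oxy]-3-(triethylsilyloxy)butanal | COc1ccc(COC[C@H](O[Si](CC)(CC)CC)[C@H](CC=C)C=O)cc1 | intermediate
10 | 2-[(trimethylsilyl)methyl]prop-2-en-1-yl acetate | CC(=O)OCC(=C)C[Si](C)(C)C | starting material
11 | (4S,5R,6R)-5-allyl-4-hydroxy-7-[(4-methoxybenzyl)oxy]-2-methylidene-6-(triethylsilyloxy)heptyl acetate | COc1ccc(COC[C@H](O[Si](CC)(CC)CC)[C@H](CC=C)[C@@H](O)CC(=C)COC(C)=O)cc1 | intermediate
12 | (4S,5R,6R)-5-allyl-7-[(4-methoxybenzyl)oxy]-2-methylidene-6-(triethylsilyloxy)-4-(triisopropylsilyloxy)heptyl acetate | COc1ccc(COC[C@H](O[Si](CC)(CC)CC)[C@H](CC=C)[C@@H](O[Si](C(C)C)(C(C)C)C(C)C)CC(=C)COC(C)=O)cc1 | intermediate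
13 | (4S,5R,6R)-5-allyl-7-[(4-methoxybenzyl)oxy]-2-methylidene-6-(triethylsilyloxy)-4-(triisopropylsilyloxy)heptan-1-ol | COc1ccc(COC[C@H](O[Si](CC)(CC)CC)[C@H](CC=C)[C@@H](O[Si](C(C)C)(C(C)C)C(C)C)CC(=C)CO)cc1 | intermediate
14 | {(2S)-2-[(2S,3R,4R)-3-allyl-5-[(4-methoxybenzyl)oxy]-4-(triethylsilyloxy)-2-(triisopropylsilyloxy)pentyl]oxiran-2-yl}methanol | COc1ccc(COC[C@H](O[Si](CC)(CC)CC)[C@H](CC=C)[C@@H](O[Si](C(C)C)(C(C)C)C(C)C)C[C@]2(CO)CO2)cc1 | intermediate
15 | (2S,4S,5R,6R)-5-allyl-7-[(4-methoxybenzyl)oxy]-2-methyl-6-(triethylsilyloxy)-4-(triisopropylsilyloxy)heptane-1,2-diol | COc1ccc(COC[C@H](O[Si](CC)(CC)CC)[C@H](CC=C)[C@@H](O[Si](C(C)C)(C(C)C)C(C)C)C[C@](C)(O)CO)cc1 | intermediate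
16 | (2S,4S,5R,6R)-5-allyl-7-[(4-methoxybenzyl)oxy]-2-methyl-1,2,6-tris(triethylsilyloxy)-4-(triisopropylsilyloxy)heptane | COc1ccc(COC[C@H](O[Si](CC)(CC)CC)[C@H](CC=C)[C@@H](O[Si](C(C)C)(C(C)C)C(C)C)C[C@](C)(O[Si](CC)(CC)CC)CO[Si](CC)(CC)CC)cc1 | intermediate
17 | 2,3-dihydroxypropyl analogue of 16 (diol from the allyl group; new carbinol unassigned) | COc1ccc(COC[C@H](O[Si](CC)(CC)CC)[C@H](CC(O)CO)[C@@H](O[Si](C(C)C)(C(C)C)C(C)C)C[C@](C)(O[Si](CC)(CC)CC)CO[Si](CC)(CC)CC)cc1 | intermediate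
18 | (3R,4S,6S)-3-{(1R)-2-[(4-methoxybenzyl)oxy]-1-(triethylsilyloxy)ethyl}-6-methyl-6,7-bis(triethylsilyloxy)-4-(triisopropylsilyloxy)heptanal | COc1ccc(COC[C@H](O[Si](CC)(CC)CC)[C@H](CC=O)[C@@H](O[Si](C(C)C)(C(C)C)C(C)C)C[C@](C)(O[Si](CC)(CC)CC)CO[Si](CC)(CC)CC)cc1 | intermediate
19 | 2-[(dimethylamino)methyl] derivative of 18 (Mannich base; C2 epimers) | COc1ccc(COC[C@H](O[Si](CC)(CC)CC)[C@H](C(CN(C)C)C=O)[C@@H](O[Si](C(C)C)(C(C)C)C(C)C)C[C@](C)(O[Si](CC)(CC)CC)CO[Si](CC)(CC)CC)cc1 | intermediate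
20 | (3R,4S,6S)-3-{(1R)-2-[(4-methoxybenzyl)oxy]-1-(triethylsilyloxy)ethyl}-6-methyl-2-methylidene-6,7-bis(triethylsilyloxy)-4-(triisopropylsilyloxy)heptanal | COc1ccc(COC[C@H](O[Si](CC)(CC)CC)[C@H](C(=C)C=O)[C@@H](O[Si](C(C)C)(C(C)C)C(C)C)C[C@](C)(O[Si](CC)(CC)CC)CO[Si](CC)(CC)CC)cc1 | intermediate
21 | (3R,4S,6S)-3-{(1R)-2-[(4-methoxybenzyl)oxy]-1-(triethylsilyloxy)ethyl}-6-methyl-2-methylidene-6,7-bis(triethylsilyloxy)-4-(triisopropylsilyloxy)heptan-1-ol | COc1ccc(COC[C@H](O[Si](CC)(CC)CC)[C@H](C(=C)CO)[C@@H](O[Si](C(C)C)(C(C)C)C(C)C)C[C@](C)(O[Si](CC)(CC)CC)CO[Si](CC)(CC)CC)cc1 | intermediate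
22 | 1-O-(tert-butyldimethylsilyl) ether of 21 | COc1ccc(COC[C@H](O[Si](CC)(CC)CC)[C@H](C(=C)CO[Si](C)(C)C(C)(C)C)[C@@H](O[Si](C(C)C)(C(C)C)C(C)C)C[C@](C)(O[Si](CC)(CC)CC)CO[Si](CC)(CC)CC)cc1 | intermediate
23 | (2S,4S,5R,6R)-5-[3-(tert-butyldimethylsilyloxy)prop-1-en-2-yl]-7-[(4-methoxybenzyl)oxy]-2-methyl-2,6-bis(triethylsilyloxy)-4-(triisopropylsilyloxy)heptanal | COc1ccc(COC[C@H](O[Si](CC)(CC)CC)[C@H](C(=C)CO[Si](C)(C)C(C)(C)C)[C@@H](O[Si](C(C)C)(C(C)C)C(C)C)C[C@](C)(O[Si](CC)(CC)CC)C=O)cc1 | intermediate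
24 | (1E,3S,5S,6R,7R)-6-[3-(tert-butyldimethylsilyloxy)prop-1-en-2-yl]-1-iodo-8-[(4-methoxybenzyl)oxy]-3-methyl-3,7-bis(triethylsilyloxy)-5-(triisopropylsilyloxy)oct-1-ene | COc1ccc(COC[C@H](O[Si](CC)(CC)CC)[C@H](C(=C)CO[Si](C)(C)C(C)(C)C)[C@@H](O[Si](C(C)C)(C(C)C)C(C)C)C[C@](C)(O[Si](CC)(CC)CC)/C=C/I)cc1 | intermediate
25 | (2R,3R,4S,6S,7E)-3-[3-(tert-butyldimethylsilyloxy)prop-1-en-2-yl]-8-iodo-6-methyl-2,6-bis(triethylsilyloxy)-4-(triisopropylsilyloxy)oct-7-en-1-ol | OC[C@H](O[Si](CC)(CC)CC)[C@H](C(=C)CO[Si](C)(C)C(C)(C)C)[C@@H](O[Si](C(C)C)(C(C)C)C(C)C)C[C@](C)(O[Si](CC)(CC)CC)/C=C/I | intermediate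
26 | (2R,3R,4S,6S,7E)-3-[3-(tert-butyldimethylsilyloxy)prop-1-en-2-yl]-8-iodo-6-methyl-2,6-bis(triethylsilyloxy)-4-(triisopropylsilyloxy)oct-7-enal | O=C[C@H](O[Si](CC)(CC)CC)[C@H](C(=C)CO[Si](C)(C)C(C)(C)C)[C@@H](O[Si](C(C)C)(C(C)C)C(C)C)C[C@](C)(O[Si](CC)(CC)CC)/C=C/I | intermediate
27 | ethyl 2-[bis(2,2,2-trifluoroethoxy)phosphoryl]propanoate | CCOC(=O)C(C)P(=O)(OCC(F)(F)F)OCC(F)(F)F | starting material
28 | ethyl (2Z,4S,5R,6S,8S,9E)-5-[3-(tert-butyldimethylsilyloxy)prop-1-en-2-yl]-10-iodo-2,8-dimethyl-4,8-bis(triethylsilyloxy)-6-(triisopropylsilyloxy)deca-2,9-dienoate | CCOC(=O)/C(C)=C\[C@H](O[Si](CC)(CC)CC)[C@H](C(=C)CO[Si](C)(C)C(C)(C)C)[C@@H](O[Si](C(C)C)(C(C)C)C(C)C)C[C@](C)(O[Si](CC)(CC)CC)/C=C/I | intermediate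
29 | (2Z,4S,5R,6S,8S,9E)-5-[3-(tert-butyldimethylsilyloxy)prop-1-en-2-yl]-10-iodo-2,8-dimethyl-4,8-bis(triethylsilyloxy)-6-(triisopropylsilyloxy)deca-2,9-dien-1-ol | OC/C(C)=C\[C@H](O[Si](CC)(CC)CC)[C@H](C(=C)CO[Si](C)(C)C(C)(C)C)[C@@H](O[Si](C(C)C)(C(C)C)C(C)C)C[C@](C)(O[Si](CC)(CC)CC)/C=C/I | intermediate
30 | (2Z,4S,5R,6S,8S,9E)-5-[3-(tert-butyldimethylsilyloxy)prop-1-en-2-yl]-10-iodo-2,8-dimethyl-4,8-bis(triethylsilyloxy)-6-(triisopropylsilyloxy)deca-2,9-dienal | O=C/C(C)=C\[C@H](O[Si](CC)(CC)CC)[C@H](C(=C)CO[Si](C)(C)C(C)(C)C)[C@@H](O[Si](C(C)C)(C(C)C)C(C)C)C[C@](C)(O[Si](CC)(CC)CC)/C=C/I | intermediate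
31 | (6S,7R,8S,10S)-12-(tert-butyldimethylsilyloxy)-6,10-bis(triethylsilyloxy)-8-(triisopropylsilyloxy)germacra-1E,4Z,11(13)-trien-3-ol (both C3 epimers) | CC[Si](CC)(CC)O[C@H]1/C=C(/C)C(O)/C=C/[C@@](C)(O[Si](CC)(CC)CC)C[C@H](O[Si](C(C)C)(C(C)C)C(C)C)[C@H]1C(=C)CO[Si](C)(C)C(C)(C)C | intermediate
32 | (6S,7S,8S,10S)-8-(triisopropylsilyloxy)germacra-1E,4Z,11(13)-triene-3,6,10,12-tetrol (both C3 epimers) | O[C@H]1/C=C(/C)C(O)/C=C/[C@@](C)(O)C[C@H](O[Si](C(C)C)(C(C)C)C(C)C)[C@H]1C(=C)CO | intermediate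
33 | (6S,7S,8S,10S)-3,10-dihydroxy-8-(triisopropylsilyloxy)germacra-1E,4Z,11(13)-trien-12,6-olide (both C3 epimers) | C=C1C(=O)O[C@H]2/C=C(/C)C(O)/C=C/[C@@](C)(O)C[C@H](O[Si](C(C)C)(C(C)C)C(C)C)[C@@H]12 | intermediate
34 | (6S,7S,8S,10S)-10-hydroxy-3-oxo-8-(triisopropylsilyloxy)germacra-1E,4Z,11(13)-trien-12,6-olide | C=C1C(=O)O[C@H]2/C=C(/C)C(=O)/C=C/[C@@](C)(O)C[C@H](O[Si](C(C)C)(C(C)C)C(C)C)[C@@H]12 | intermediate
35 | (6S,7R,8S,10S)-8,10-dihydroxy-3-oxogermacra-1E,4Z,11(13)-trien-12,6-olide | C=C1C(=O)O[C@H]2/C=C(/C)C(=O)/C=C/[C@@](C)(O)C[C@H](O)[C@@H]12 | intermediate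
36 | (Z)-2-methylbut-2-enoic acid (angelic acid) | C/C=C(/C)C(=O)O | starting material
37 | (6S,7R,8S,10S)-10-hydroxy-8-[(Z)-2-methylbut-2-enoyloxy]-3-oxogermacra-1E,4Z,11(13)-trien-12,6-olide | C=C1C(=O)O[C@H]2/C=C(/C)C(=O)/C=C/[C@@](C)(O)C[C@H](OC(=O)/C(C)=C\C)[C@@H]12 | intermediate
38 | (3S,6S,7R,8S,10S)-3,10-dihydroxy-8-[(Z)-2-methylbut-2-enoyloxy]germacra-1E,4Z,11(13)-trien-12,6-olide (CNP0262559.5) | C=C1C(=O)O[C@H]2/C=C(/C)[C@@H](O)/C=C/[C@@](C)(O)C[C@H](OC(=O)/C(C)=C\C)[C@@H]12 | target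

**Total step count:** 28. **Longest linear sequence:** 28 steps (1 → 38); the route is fully linear.

**Three steps most likely to fail, each with one fallback**

Step 23 (closing the strained ten-membered ring on an open-chain, heavily silylated substrate). The fallback reverses the order of ring formation and sets out from 29. PMB trichloroacetimidate with PPTS gives the 3-O-PMB ether F2. HF·pyridine/pyridine removes the two TES groups and the primary TBS group and gives the triol F3. TEMPO/PhI(OAc)2 oxidises C12 and closes the α-methylene lactone F4. DDQ frees the allylic alcohol F5, and Dess–Martin periodinane gives the Z-enal lactone F6. The CrCl2/NiCl2 closure is then run on this conformationally restricted cis-fused lactone and gives 33, which rejoins the route at the second stage of step 25.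

Step 28 (facial selectivity at C3 in a macrocyclic cross-conjugated dienone may follow ring conformation and not the catalyst). The fallback uses substrate control with recycling and sets out from 37. NaBH4/CeCl3·7H2O in MeOH at −78 °C gives 38 together with the (3R)-epimer F7. The two are separated, and F7 is re-oxidised with MnO2 to 37 and resubmitted. The fallback comes back to the route at 38.

Step 6 (C8 selectivity with this deactivated, functionalised allylsilane may be lower than for simple enolsilanes). The fallback sets C8 by reagent-controlled reduction instead of by the C–C bond formation and sets out from 11, taken as the C8 epimer mixture. Dess–Martin periodinane gives the C8 ketone F1. Reduction with (R)-2-methyl-CBS-oxazaborolidine and catecholborane at −78 °C (branched C7 as large group, C9 methylene as small group) returns (8S)-11.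

**Further compounds**
F1 | step 6 | (5S,6R)-5-allyl-7-[(4-methoxybenzyl)oxy]-2-methylidene-4-oxo-6-(triethylsilyloxy)heptyl acetate | COc1ccc(COC[C@H](O[Si](CC)(CC)CC)[C@H](CC=C)C(=O)CC(=C)COC(C)=O)cc1
F2 | step 23 | 1-O-(4-methoxybenzyl) ether of 29 | COc1ccc(COC/C(C)=C\[C@H](O[Si](CC)(CC)CC)[C@H](C(=C)CO[Si](C)(C)C(C)(C)C)[C@@H](O[Si](C(C)C)(C(C)C)C(C)C)C[C@](C)(O[Si](CC)(CC)CC)/C=C/I)cc1
F3 | step 23 | triol from F2 (6-OH, 10-OH, 12-OH free; 8-O-TIPS and 3-O-PMB kept) | COc1ccc(COC/C(C)=C\[C@H](O)[C@H](C(=C)CO)[C@@H](O[Si](C(C)C)(C(C)C)C(C)C)C[C@](C)(O)/C=C/I)cc1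
F4 | step 23 | cis-β,γ-disubstituted α-methylene-γ-butyrolactone from F3 (3-O-PMB, 8-O-TIPS, vinyl iodide) | COc1ccc(COC/C(C)=C\[C@@H]2OC(=O)C(=C)[C@@H]2[C@@H](O[Si](C(C)C)(C(C)C)C(C)C)C[C@](C)(O)/C=C/I)cc1
F5 | step 23 | C3 allylic alcohol of the lactone F4 after PMB removal | OC/C(C)=C\[C@@H]1OC(=O)C(=C)[C@@H]1[C@@H](O[Si](C(C)C)(C(C)C)C(C)C)C[C@](C)(O)/C=C/I
F6 | step 23 | Z-enal lactone vinyl iodide | O=C/C(C)=C\[C@@H]1OC(=O)C(=C)[C@@H]1[C@@H](O[Si](C(C)C)(C(C)C)C(C)C)C[C@](C)(O)/C=C/I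
F7 | step 28 | (3R)-epimer of 38 | C=C1C(=O)O[C@H]2/C=C(/C)[C@H](O)/C=C/[C@@](C)(O)C[C@H](OC(=O)/C(C)=C\C)[C@@H]12
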